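(All runs come from a simulation from invented constants; scatter was added.)

The leftover nucleophile in the flask at 1.5 h came in two kinds, free and bound as protonated nucleophile, and I reckoned the split from the acid released in all, bound forms counted.

common to all: electrophile 0.10 M
- theta: nucleophile 0.20 M; free base 0.17 M; protic impurity 5 mM; run made earlier
- zeta: nucleophile 0.20 M; free base 0.26 M; protic impurity 5 mM; run made earlier
- beta: nucleophile 0.20 M; free base 0.12 M; protic impurity 10 mM; run made earlier
- flask: nucleophile 0.200 M; free base 0.120 M; protic impurity 5.00 mM; time 1.5 h

| run | time / min | electrophile / % | target / % |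
|---|---|---|---|
| theta | 5.00 | 88.6 | 8.0 |
| theta | 15.0 | 68.8 | 16.6 |
| theta | 25.0 | 53.2 | 20.7 |
| theta | 40.0 | 35.7 | 21.4 |
| theta | 50.0 | 28.2 | 21.7 |
| zeta | 5.00 | 89.1 | 8.2 |
| zeta | 15.0 | 68.5 | 16.7 |
| zeta | 25.0 | 53.5 | 20.9 |
| zeta | 40.0 | 36.7 | 21.2 |
| zeta | 50.0 | 28.3 | 21.0 |
| beta | 5.00 | 88.9 | 8.4 |
| beta | 15.0 | 68.7 | 17.4 |
| beta | 25.0 | 52.7 | 20.4 |
| beta | 40.0 | 36.8 | 21.3 |
| beta | 50.0 | 29.0 | 21.7 |

(scatter of a reading: 0.3 percentage points)

- percent here means electrophile units held: one side product counts as two
- reactions considered so far: electrophile + nucleophile -> acid set free + target; acid set free + free base <-> salt of the base; electrophile + target -> side product; nucleophile + acid set free <-> protonated nucleophile; protic impurity + free base -> quenched reagent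
- the earlier runs do not show how much of nucleophile is bound; that part of a forecast is a guess

* part of the electrophile that has reacted at 1.5 h
* share of the unused nucleophile that is free and not bound as protonated nucleophile, at 1.5 h

Each target made sets free one acid, and a side product counts two electrophile units from one acid, so the acid released in all, free and bound, is half the sum of reacted electrophile and target. At the last reading the electrophile stood at 28.2%, 28.3% and 29.0% in theta, zeta and beta, so I read the flask off theta. Theta's whole run gave a rate of 0.0253 min⁻¹, hence a first estimate of 10.3% left in the flask. But its last interval ran slower, at 0.0236 min⁻¹, so I put that rate back and went round once more: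

electrophile left = 28.2% × exp(−0.0236 min⁻¹ × (90 min − 50.0 min)) = 11.0%

With target taken flat near theta's 21.7%, my estimate of the acid released in all came to 0.0554 M.

In one extreme version of the flask, free base catches each acid and no nucleophile is bound. In the other, nucleophile catches each acid and loses 2 per acid, one reacted and one bound:

free share = (charge − 2 × acid) / (charge − acid) = 61.7%

This free share, free nucleophile over unused nucleophile, is the low end. Theta's acid rate per electrophile fell to 0.593 of its early value. First order in nucleophile predicts 0.580 at the bound end and 0.795 at the free end, so I stayed at the low end, as a guess.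

The forecast said 88% and 63%, slightly apart from my 89.0% and 61.7%, and warned: “Second order in nucleophile would fit equally well”.

The flask gave 88.5% reacted and a free share of 63.0%, against my 61.7%.

    electrophile + nucleophile → acid set free + target (k = 0.110 M⁻¹ min⁻¹)
    acid set free + free base ⇌ salt of the base (K = 13.0 M⁻¹, k = 1.80 M⁻¹ min⁻¹)
    electrophile + target → side product (k = 0.560 M⁻¹ min⁻¹)
    nucleophile + acid set free ⇌ protonated nucleophile, settled at all times (K = 1600 M⁻¹)
    protic impurity + free base → quenched reagent (k = 39.0 M⁻¹ min⁻¹)

The neighbouring flask is the same recipe with 0.040 M of electrophile. Its target 45.6% and side product 44.4% count 0.0271 M of acid released in all, so the same free share came to 84.3%, and that neighbour gave a higher share than the flask, 84.5%.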